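**Retrosynthetic overview**

1. The target is read as oritin-(4α→6)-oritin. After the O-benzyl groups, the last bond cut is the interflavan C4–C6 bond (ring C to ring D), made by Friedel–Crafts capture of the C4 cation of a flavan-3,4-diol by a flavan-3-ol, trans to the 3-OH.
2. Both partners are one compound: the benzylated (2R,3S)-flavan-3,4-diol is the electrophile as it stands and becomes the nucleophile after ionic removal of its 4-OH.
3. Key disconnection of that diol: O1–C2 and C4a–C4 of the pyran ring, a formal [3+3] union of a ring A phenol (2,3-bis(benzyloxy)phenol) with a trans-2,3-epoxy aldehyde that carries ring B.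
4. Enabling feature: O1 is a phenolic oxygen on C8a whose only free ortho carbon C4a bears C4 (an O,C-1,3-dinucleophile). C4–C3–C2 has oxygen on C4 and C3, and C2 is benzylic to the electron-rich ring B (aldehyde carbon plus oxirane as 1,3-dielectrophile). C4 is also para to O7, so its hydroxyl is later a leaving group.
5. Ring order: rings A, B, D and E are bought as arenes; pyran rings C and F both arise in the one key annulation (one batch, used twice); absolute configuration comes from an organocatalytic enal epoxidation.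

Key step: step 5

Remark on the chemistry: the SMILES is read as (2R,3S,4R) in the upper unit (2,3-trans, 3,4-trans, the ring D substituent at C4 opposite to the 3-OH) and (2R,3S) in the lower unit. Flavan numbering (O1, C2–C4, C4a, C5–C8, C8a) and rings A/B/C (upper unit) and D/E/F (lower unit) are used throughout.

**Route**

Step 1
Reactants: 1 2,3-dihydroxybenzaldehyde
Product: 2 2,3-bis(benzyloxy)benzaldehyde
Conditions: BnBr (2.3 equiv), K2CO3, DMF, 60 °C
Reagents that add atoms: benzyl bromide, BrCc1ccccc1
Why: Williamson etherification (SN2 of both phenoxides on benzyl bromide) should give benzyl ethers that survive every later step and are removed together at the end.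

Step 2
Reactants: 2 2,3-bis(benzyloxy)benzaldehyde
Product: 4 2,3-bis(benzyloxy)phenol, via aryl formate 3 (not isolated)
Conditions: mCPBA, CH2Cl2, 0 °C to rt; then MeOH, Et3N (cat.), rt
Reagents that add atoms: mCPBA (3-chloroperoxybenzoic acid), OOC(=O)c1cccc(Cl)c1
Why: Baeyer–Villiger (Dakin-type) oxidation of the electron-rich ortho-alkoxybenzaldehyde should proceed with aryl migration to the formate, whose mild methanolysis unveils the phenol oxygen that becomes O1.

Step 3
Reactants: 5 3,4-bis(benzyloxy)benzaldehyde
Product: 6 (E)-3-[3,4-bis(benzyloxy)phenyl]prop-2-enal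
Conditions: Ph3P=CHCHO (1.1 equiv), toluene, 80 °C
Reagents that add atoms: (triphenylphosphoranylidene)acetaldehyde, O=CC=P(c1ccccc1)(c1ccccc1)c1ccccc1
Why: Wittig olefination with the stabilised formyl ylide should give the (E)-enal, the geometry that later becomes the trans-oxirane.

Step 4
Reactants: 6 (E)-3-[3,4-bis(benzyloxy)phenyl]prop-2-enal
Product: 7 (2R,3S)-3-[3,4-bis(benzyloxy)phenyl]oxirane-2-carbaldehyde (trans)
Conditions: (R)-2-[bis(3,5-bis(trifluoromethyl)phenyl)(trimethylsilyloxy)methyl]pyrrolidine (10 mol%), 35% aq. H2O2, CH2Cl2, rt; used without chromatography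
Reagents that add atoms: hydrogen peroxide, OO
Why: In this iminium–enamine epoxidation of an enal (Jørgensen epoxidation), H2O2 should add to the (E)-iminium on the face left open by the bulky diarylsilyloxymethyl group (setting the benzylic carbon), and the enamine then closes the trans-oxirane on the peroxide oxygen (setting the aldehyde-bearing carbon); the (R)-catalyst is the enantiomer expected to give the (2R,3S) product.

Step 5
Reactants: 4 2,3-bis(benzyloxy)phenol; 7 (2R,3S)-3-[3,4-bis(benzyloxy)phenyl]oxirane-2-carbaldehyde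
Product: 10 (2R,3S,4R)-7,8-bis(benzyloxy)-2-[3,4-bis(benzyloxy)phenyl]chromane-3,4-diol, via magnesium phenoxide 8 (not isolated), via epoxy carbinol 9 (not isolated)
Conditions: 4 (1.05 equiv), n-Bu2Mg (0.5 equiv), toluene/CH2Cl2, 0 °C; 7 (1.0 equiv), −20 °C to rt; then Ti(OiPr)4 (1.2 equiv), rt; aq. potassium sodium tartrate work-up
Reagents that add atoms: none
Why: Proposed new method: the magnesium phenoxide 8 binds the aldehyde oxygen of 7 at divalent magnesium and adds through its only free ortho carbon in a six-membered, metal-templated transition state (C4a–C4 bond), and in the resulting 2,3-epoxy alkoxide 9 the neighbouring phenol oxygen then opens the oxirane at its remote, benzylic carbon (O1–C2 bond), so that the phenol acts as a 1,3-O,C-dinucleophile and the epoxy aldehyde as a 1,3-dielectrophile in a formal [3+3] annulation. The closest known reaction types are the ortho-specific hydroxyalkylation of magnesium phenoxides with aldehydes (alpha-alkoxy aldehydes included), the Ti(OiPr)4-mediated opening of 2,3-epoxy alcohols at the carbon remote from the carbinol, and the 6-endo cyclisation of 1-(2-hydroxyaryl)-3-aryl-2,3-epoxypropanes to flavan-3-ols; their merger in one flask with an epoxy aldehyde has not been shown. Ring C closes in the 6-endo-tet mode rather than 5-exo-tet at C3 because the tetravalent-titanium chelate between the C4 alkoxide and the oxirane oxygen, together with the para-benzyloxy group of ring B, polarises the benzylic C2–O bond. C3 keeps the configuration of the aldehyde-bearing oxirane carbon because its C–O bond is never broken, C2 is set by stereospecific inversion at the benzylic oxirane carbon so that the trans-oxirane gives the 2,3-trans flavan, and C4 is set by chelate-controlled addition (aldehyde and oxirane oxygens on magnesium) to the 3,4-trans carbinol, although its 4-epimer would serve equally since this centre is ionised in steps 6 and 7. The step needs ortho C-alkylation over O- or para-alkylation, secured by the magnesium template in a non-coordinating solvent and by the blocked second ortho position of 4, and it needs SN2-type opening at C2 without prior ionisation or halide opening, secured by the halide-free, non-protic medium at or below room temperature.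

Step 6
Reactants: 10 (2R,3S,4R)-7,8-bis(benzyloxy)-2-[3,4-bis(benzyloxy)phenyl]chromane-3,4-diol (the larger part of the batch)
Product: 11 (2R,3S)-7,8-bis(benzyloxy)-2-[3,4-bis(benzyloxy)phenyl]chroman-3-ol (tetra-O-benzyl-oritin)
Conditions: Et3SiH (10 equiv), TFA (2 equiv), CH2Cl2, −20 °C, high dilution
Reagents that add atoms: none
Why: In this ionic hydrogenation, TFA ionises the C4 benzylic alcohol (para to O7) and the cation should be trapped by hydride from the large excess of Et3SiH faster than by an arene, leaving C2 and C3 untouched.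

Step 7
Reactants: 10 (2R,3S,4R)-7,8-bis(benzyloxy)-2-[3,4-bis(benzyloxy)phenyl]chromane-3,4-diol; 11 (2R,3S)-7,8-bis(benzyloxy)-2-[3,4-bis(benzyloxy)phenyl]chroman-3-ol (4 equiv)
Product: 12 octa-O-benzyl-oritin-(4α→6)-oritin, i.e. (2R,3S,4S)-7,8-bis(benzyloxy)-2-[3,4-bis(benzyloxy)phenyl]-4-{(2R,3S)-7,8-bis(benzyloxy)-2-[3,4-bis(benzyloxy)phenyl]-3-hydroxychroman-6-yl}chroman-3-ol (4-aryl trans to 3-OH; the C4 descriptor differs from that of the target only through the benzyl groups)
Conditions: TiCl4 (1.1 equiv), CH2Cl2, −30 to 0 °C, slow addition of 10 to 11; excess 11 recovered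
Reagents that add atoms: none
Why: In this Friedel–Crafts alkylation (biomimetic flavan-3,4-diol/flavan-3-ol coupling), Lewis-acid ionisation of the 4-OH gives the C4 benzylic cation, which should be captured by the most nucleophilic arene position of 11 (C6 of ring D, para to O1 and ortho to O7) on the face anti to the 3-OH to set the 3,4-trans C4 centre, with the excess of 11 suppressing self-condensation.

Step 8
Reactants: 12 octa-O-benzyl-oritin-(4α→6)-oritin
Product: 13 oritin-(4α→6)-oritin, i.e. (2R,3S,4R)-2-(3,4-dihydroxyphenyl)-4-[(2R,3S)-2-(3,4-dihydroxyphenyl)-3,7,8-trihydroxychroman-6-yl]chromane-3,7,8-triol (target)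
Conditions: H2 (1 atm), Pd(OH)2/C, THF/MeOH/H2O, rt; filtration and concentration under argon
Reagents that add atoms: none
Why: Heterogeneous hydrogenolysis should cleave the eight aryl benzyl ethers while the doubly benzylic C4–C6 bond and the C2–O1 bonds persist under these mild conditions, so that no stereocentre is touched.

**Compound list**

1 | 2,3-dihydroxybenzaldehyde | O=Cc1cccc(O)c1O | starting material
2 | 2,3-bis(benzyloxy)benzaldehyde | O=Cc1cccc(OCc2ccccc2)c1OCc1ccccc1 | intermediate
3 | 2,3-bis(benzyloxy)phenyl formate | O=COc1cccc(OCc2ccccc2)c1OCc1ccccc1 | intermediate (not isolated)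
4 | 2,3-bis(benzyloxy)phenol | Oc1cccc(OCc2ccccc2)c1OCc1ccccc1 | intermediate
5 | 3,4-bis(benzyloxy)benzaldehyde | O=Cc1ccc(OCc2ccccc2)c(OCc2ccccc2)c1 | starting material
6 | (E)-3-[3,4-bis(benzyloxy)phenyl]prop-2-enal | O=C/C=C/c1ccc(OCc2ccccc2)c(OCc2ccccc2)c1 | intermediate
7 | (2R,3S)-3-[3,4-bis(benzyloxy)phenyl]oxirane-2-carbaldehyde | O=C[C@@H]1O[C@H]1c1ccc(OCc2ccccc2)c(OCc2ccccc2)c1 | intermediate
8 | magnesium bis[2,3-bis(benzyloxy)phenoxide] | [Mg+2].[O-]c1cccc(OCc2ccccc2)c1OCc1ccccc1.[O-]c1cccc(OCc2ccccc2)c1OCc1ccccc1 | intermediate (not isolated)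
9 | 6-{(R)-hydroxy[(2S,3S)-3-(3,4-bis(benzyloxy)phenyl)oxiran-2-yl]methyl}-2,3-bis(benzyloxy)phenol (present as its metal alkoxide, drawn neutral) | O[C@H](c1ccc(OCc2ccccc2)c(OCc2ccccc2)c1O)[C@@H]1O[C@H]1c1ccc(OCc2ccccc2)c(OCc2ccccc2)c1 | intermediate (not isolated)
10 | (2R,3S,4R)-7,8-bis(benzyloxy)-2-[3,4-bis(benzyloxy)phenyl]chromane-3,4-diol (2,3-trans, 3,4-trans) | C(c1ccccc1)Oc1ccc([C@H]2Oc3c(ccc(OCc4ccccc4)c3OCc3ccccc3)[C@@H](O)[C@@H]2O)cc1OCc1ccccc1 | intermediate
11 | (2R,3S)-7,8-bis(benzyloxy)-2-[3,4-bis(benzyloxy)phenyl]chroman-3-ol | C(c1ccccc1)Oc1ccc([C@H]2Oc3c(ccc(OCc4ccccc4)c3OCc3ccccc3)C[C@@H]2O)cc1OCc1ccccc1 | intermediate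
12 | octa-O-benzyl-oritin-(4α→6)-oritin | C(c1ccccc1)Oc1ccc([C@H]2Oc3c(ccc(OCc4ccccc4)c3OCc3ccccc3)[C@@H](c3cc4c(c(OCc5ccccc5)c3OCc3ccccc3)O[C@H](c3ccc(OCc5ccccc5)c(OCc5ccccc5)c3)[C@@H](O)C4)[C@@H]2O)cc1OCc1ccccc1 | intermediate
13 | oritin-(4α→6)-oritin | Oc1ccc([C@H]2Oc3c(ccc(O)c3O)[C@@H](c3cc4c(c(O)c3O)O[C@H](c3ccc(O)c(O)c3)[C@@H](O)C4)[C@@H]2O)cc1O | target

**Step count and risks**

Total step count: 8.
Longest linear sequence: 6 steps (5 → 6 → 7 → 10 → 11 → 12 → 13, steps 3 to 8).

The three steps most likely to fail:

First, step 5 (the proposed new method).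
- What may go wrong: the ortho C-alkylation may be slower than decomposition of the epoxy aldehyde; the carbinol alkoxide may trigger epoxide migration; the phenol may close 5-exo; or C2 may ionise before ring closure and lose the stereospecific inversion.
- Fallback (known chemistry, from 5 back to 10): commercial 2,3,4-trihydroxyacetophenone is benzylated at its two non-chelated hydroxyls (BnBr, K2CO3, acetone) to give 1-[3,4-bis(benzyloxy)-2-hydroxyphenyl]ethanone F1. This is protected (MOMCl, iPr2NEt) as 1-[3,4-bis(benzyloxy)-2-(methoxymethoxy)phenyl]ethanone F2. Claisen–Schmidt condensation of F2 with 5 (KOH, EtOH) should give the (E)-chalcone F3. Juliá–Colonna epoxidation (poly-L-leucine, urea–H2O2 adduct, DBU, THF) should give the (2R,3S)-epoxy ketone F4. Acid (HCl, MeOH/THF) removes the MOM group and lets the freed phenol close 6-endo with inversion to the (2R,3R)-trans-dihydroflavonol F5. NaBH4 reduction then should return the route at 10.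

Second, step 7.
- What may go wrong: the C4 cation may be captured by ring A of a second molecule of 10 or of the product (oligomerisation), attack may occur at C5 of ring D, and facial selectivity at C4 may be incomplete.

Third, step 4.
- What may go wrong: iminium formation from the electron-rich enal may be slow, and the para-alkoxyaryl oxirane may open or rearrange under the aqueous peroxide conditions, eroding yield and enantiopurity.
- Fallback (from 6 back to 7): the epoxide is made at the alcohol oxidation level by hydroxyl-directed catalysis. Luche reduction (NaBH4, CeCl3·7H2O, MeOH) gives (E)-3-[3,4-bis(benzyloxy)phenyl]prop-2-en-1-ol F6. Sharpless asymmetric epoxidation (Ti(OiPr)4, L-(+)-diisopropyl tartrate, t-BuOOH, 4 Å molecular sieves, CH2Cl2, −20 °C) should give [(2S,3S)-3-[3,4-bis(benzyloxy)phenyl]oxiran-2-yl]methanol F7. Parikh–Doering oxidation (SO3·pyridine, DMSO, iPr2NEt) returns the route at 7.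

**Further compounds**

F1 | step 5 | 1-[3,4-bis(benzyloxy)-2-hydroxyphenyl]ethanone | CC(=O)c1ccc(OCc2ccccc2)c(OCc2ccccc2)c1O
F2 | step 5 | 1-[3,4-bis(benzyloxy)-2-(methoxymethoxy)phenyl]ethanone | CC(=O)c1ccc(OCc2ccccc2)c(OCc2ccccc2)c1OCOC
F3 | step 5 | (E)-1-[3,4-bis(benzyloxy)-2-(methoxymethoxy)phenyl]-3-[3,4-bis(benzyloxy)phenyl]prop-2-en-1-one | O=C(/C=C/c1ccc(OCc2ccccc2)c(OCc2ccccc2)c1)c1ccc(OCc2ccccc2)c(OCc2ccccc2)c1OCOC
F4 | step 5 | [3,4-bis(benzyloxy)-2-(methoxymethoxy)phenyl]{(2R,3S)-3-[3,4-bis(benzyloxy)phenyl]oxiran-2-yl}methanone | O=C([C@@H]1O[C@H]1c1ccc(OCc2ccccc2)c(OCc2ccccc2)c1)c1ccc(OCc2ccccc2)c(OCc2ccccc2)c1OCOC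
F5 | step 5 | (2R,3R)-7,8-bis(benzyloxy)-2-[3,4-bis(benzyloxy)phenyl]-3-hydroxychroman-4-one | C(c1ccccc1)Oc1ccc([C@H]2Oc3c(ccc(OCc4ccccc4)c3OCc3ccccc3)C(=O)[C@@H]2O)cc1OCc1ccccc1
F6 | step 4 | (E)-3-[3,4-bis(benzyloxy)phenyl]prop-2-en-1-ol | OC/C=C/c1ccc(OCc2ccccc2)c(OCc2ccccc2)c1
F7 | step 4 | [(2S,3S)-3-[3,4-bis(benzyloxy)phenyl]oxiran-2-yl]methanol | OC[C@@H]1O[C@H]1c1ccc(OCc2ccccc2)c(OCc2ccccc2)c1
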